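**Retrosynthetic overview**
1. Target 7 ⇒ 6: the last step is chemoselective benzoylation of the primary OH.
2. 6 ⇒ 4: the C1–C6 bond and the quaternary carbinol come from a reductive α-ketol ring contraction. C6 of a 7-hydroxycyclohept-2-enone shifts from C7 to the C1 carbonyl, and C7 leaves the ring as CHO, then CH2OH.
3. 4 ⇒ 3: the C6/C7 cis-diol comes from osmylation anti to the C5 hydroxyl.
4. 3 ⇒ 2 ⇒ 1: enantioselective monobenzoylation of the meso diol obtained by distal cis-dihydroxylation of tropone.
5. Ring order: the seven-membered carbocycle comes with tropone. The six-membered ring is made from it once, in step 4, and no other ring is formed.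

The diamine catalyst of step 2 is taken as whichever enantiomer acylates the pro-R carbinol of 2. Both enantiomers are available from proline.

Seven-membered compounds use tropone numbering (C1 = carbonyl). Six-membered compounds use target numbering (C1 = quaternary carbinol).

**Step 1**
Reactants: 1 tropone (cyclohepta-2,4,6-trien-1-one)
Product: 2 meso-(4R,5S)-4,5-dihydroxycyclohepta-2,6-dien-1-one (cis-diol)
Conditions: OsO4 (1 mol %), NMO (1.05 equiv), citric acid (0.5 equiv), acetone–H2O 4:1, 0 °C
Reagents that add atoms: N-methylmorpholine N-oxide, C[N+]1([O-])CCOCC1; water, O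
Why: Catalytic OsO4/NMO cis-dihydroxylation, in which the electrophilic oxidant takes C4=C5, the only C=C not attached directly to the carbonyl (the distal selectivity seen with dienoates and trienoates), the cross-conjugated dienone formed is much less reactive so the reaction stops at the diol, and syn addition sets C4 and C5 as a meso cis pair.

**Step 2**
Reactants: 2 meso-(4R,5S)-4,5-dihydroxycyclohepta-2,6-dien-1-one
Product: 3 (4R,5S)-4-(benzoyloxy)-5-hydroxycyclohepta-2,6-dien-1-one
Conditions: BzCl (1.1 equiv), Et3N (1.1 equiv), 1-methyl-2-(isoindolin-2-ylmethyl)pyrrolidine (2 mol %; enantiomer chosen for the drawn configuration of 3), 4 Å MS, CH2Cl2–EtCN, −78 °C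
Reagents that add atoms: benzoyl chloride, O=C(Cl)c1ccccc1
Why: Catalytic enantioselective desymmetrising acylation of a meso-1,2-diol, in which the chiral N-benzoylammonium species from the proline-derived diamine distinguishes the enantiotopic carbinols, fixes the absolute configuration (4R,5S) and places the benzoate on the future C4 oxygen, while −78 °C suppresses 1,2-benzoyl migration (which would racemise 3) and loss of benzoic acid.

**Step 3**
Reactants: 3 (4R,5S)-4-(benzoyloxy)-5-hydroxycyclohepta-2,6-dien-1-one
Product: 4 (4R,5S,6S,7S)-4-(benzoyloxy)-5,6,7-trihydroxycyclohept-2-en-1-one (C4/C5 oxygens on one face, C6/C7 hydroxyls on the other)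
Conditions: OsO4 (3 mol %), NMO (1.1 equiv), citric acid (1 equiv), t-BuOH–H2O 1:1, 23 °C
Reagents that add atoms: N-methylmorpholine N-oxide, C[N+]1([O-])CCOCC1; water, O
Why: Acid-buffered catalytic OsO4/NMO cis-dihydroxylation of an enone, in which C6=C7 next to the free OH is more electron-rich than C2=C3 next to the inductively deactivating benzoate, osmylation occurs anti to the allylic oxygens (Kishi's rule, both substituents shield the same face) and so sets 6S and 7S trans to the C5 hydroxyl, and citric acid keeps turnover with the electron-poor alkene and holds the pH where benzoyl migration is slow.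

**Step 4**
Reactants: 4 (4R,5S,6S,7S)-4-(benzoyloxy)-5,6,7-trihydroxycyclohept-2-en-1-one
Product: 6 (1R,4S,5S,6S)-4,5,6-trihydroxy-4-(hydroxymethyl)cyclohex-2-en-1-yl benzoate, via ring-contracted hydroxy aldehyde 5 (not isolated)
Conditions: Mg(NTf2)2 (20 mol %), Hantzsch ester (diethyl 2,6-dimethyl-1,4-dihydropyridine-3,5-dicarboxylate, 1.3 equiv), 4 Å MS, MeCN, 50 °C, Ar, dark
Reagents that add atoms: none
Why: Proposed new method: divalent magnesium binds the C1 carbonyl and the C7 hydroxyl (with the C6 hydroxyl as a third donor) in a syn-coplanar five-membered chelate that aligns the C7–C6 σ-bond with the carbonyl π* orbital, so C6 shifts suprafacially and with retention from C7 to C1 (polar α-ketol/acyloin 1,2-shift) and the C7 carbinol configuration is relayed to the new quaternary centre with its OH cis to the C6 OH; the contraction to aldehyde 5 is estimated to be about 2 kcal/mol uphill and is pulled through by irreversible hydride transfer from the Hantzsch ester to the still chelated, strongly electrophilic α-hydroxy aldehyde, a donor too weak to reduce the ketone of 4; the closest known reaction types are Lewis-acid-catalysed α-ketol rearrangements, the molybdate- or nickel-diamine-promoted stereospecific 1,2-carbon shift of 2-ketoses to 2-C-branched aldoses (same stereochemical relay), magnesium-promoted dihydropyridine reductions of chelating carbonyl compounds, and the reductoisomerase step of the methylerythritol phosphate pathway.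

**Step 5**
Reactants: 6 (1R,4S,5S,6S)-4,5,6-trihydroxy-4-(hydroxymethyl)cyclohex-2-en-1-yl benzoate
Product: 7 [(1S,4R,5S,6S)-4-(benzoyloxy)-1,5,6-trihydroxycyclohex-2-en-1-yl]methyl benzoate (target)
Conditions: BzCl (1.05 equiv), 2,4,6-collidine (3 equiv), CH2Cl2, −40 to −20 °C
Reagents that add atoms: benzoyl chloride, O=C(Cl)c1ccccc1
Why: Chemoselective O-acylation, in which the primary OH reacts faster than the two flanked secondary hydroxyls and the tertiary hydroxyl at low temperature, no stereocentre is touched, and the weak hindered base does not trigger C4-to-C5 benzoyl migration.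

**Compound list**
1 | tropone (cyclohepta-2,4,6-trien-1-one) | O=C1C=CC=CC=C1 | starting material
2 | meso-(4R,5S)-4,5-dihydroxycyclohepta-2,6-dien-1-one | O=C1C=C[C@@H](O)[C@@H](O)C=C1 | intermediate
3 | (4R,5S)-4-(benzoyloxy)-5-hydroxycyclohepta-2,6-dien-1-one | O=C1C=C[C@@H](OC(=O)c2ccccc2)[C@@H](O)C=C1 | intermediate
4 | (4R,5S,6S,7S)-4-(benzoyloxy)-5,6,7-trihydroxycyclohept-2-en-1-one | O=C1C=C[C@@H](OC(=O)c2ccccc2)[C@@H](O)[C@H](O)[C@@H]1O | intermediate
5 | (1R,4R,5S,6S)-4-(benzoyloxy)-1,5,6-trihydroxycyclohex-2-ene-1-carbaldehyde | O=C[C@@]1(O)C=C[C@@H](OC(=O)c2ccccc2)[C@@H](O)[C@@H]1O | intermediate (not isolated)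
6 | (1R,4S,5S,6S)-4,5,6-trihydroxy-4-(hydroxymethyl)cyclohex-2-en-1-yl benzoate | OC[C@@]1(O)C=C[C@@H](OC(=O)c2ccccc2)[C@@H](O)[C@@H]1O | intermediate
7 | [(1S,4R,5S,6S)-4-(benzoyloxy)-1,5,6-trihydroxycyclohex-2-en-1-yl]methyl benzoate | O=C(OC[C@@]1(O)C=C[C@@H](OC(=O)c2ccccc2)[C@@H](O)[C@@H]1O)c1ccccc1 | target

**Total step count:** 5. **Longest linear sequence:** 5.

**Steps most likely to fail**

Step 4 (the new step).
- Expected failure modes: the shift is too slow at a temperature 4 tolerates, the chelated enone undergoes conjugate reduction, or 4 loses water and benzoic acid towards tropolone.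
- The fallback sets out from 4 and comes back at 6. It separates the two events and uses known chemistry, replacing the kinetic hydride trap with thermodynamic equilibration and recycling.
- 4 is heated with H2MoO4 (10 mol %) in water–dioxane at pH 3–4 and 75 °C. This is the established stereospecific 1,2-carbon shift of hexavalent molybdenum that equilibrates 2-ketoses with 2-C-branched aldoses. It runs through a dimolybdate complex of the carbonyl hydrate and three neighbouring hydroxyls, a donor set that 4 offers at C1, C7, C6 and C5.
- The minor aldehyde 5 is separated from 4 by chromatography and recovered 4 is resubmitted.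
- Isolated 5 is reduced with NaBH(OAc)3 in MeCN–AcOH at −20 °C to 6. This fallback makes no new compound (F0).

Step 3 (which alkene is osmylated, and benzoyl migration in 3).
- The fallback sets out from 3 and comes back at 4. It changes the substrate rather than the oxidant.
- The free hydroxyl is capped with TBSOTf and 2,6-lutidine in CH2Cl2 at −78 °C. This gives (4R,5S)-4-(benzoyloxy)-5-[(tert-butyldimethylsilyl)oxy]cyclohepta-2,6-dien-1-one F1.
- The silyl ether locks the benzoate in place, makes C6=C7 clearly the more electron-rich alkene and enlarges the anti bias.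
- The same citric-acid-buffered OsO4/NMO oxidation then gives (4R,5S,6R,7S)-4-(benzoyloxy)-5-[(tert-butyldimethylsilyl)oxy]-6,7-dihydroxycyclohept-2-en-1-one F2. The spatial arrangement is the same as in 4; the C6 descriptor changes only through priorities.
- HF·pyridine in MeCN at 0 °C releases 4.

Step 2 (level of enantioselection on an electron-poor allylic diol, and racemisation by acyl migration).
- The fallback sets out from 2 and comes back at 3. It replaces the small-molecule catalyst by a base-free biocatalytic desymmetrisation.
- Conditions: vinyl benzoate as irreversible acyl donor with an immobilised lipase (Candida antarctica lipase B or Burkholderia cepacia lipase, chosen by a short screen for the sense that gives the 4R benzoate) in MTBE at 30 °C.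
- Lipase-catalysed benzoylation of 1,2-diols with vinyl benzoate is known, and without amine base or water the benzoyl shift is minimal. This fallback makes no new compound (F0).

**Further compounds**
F0 | step 2 | none | none
F1 | step 3 | (4R,5S)-4-(benzoyloxy)-5-[(tert-butyldimethylsilyl)oxy]cyclohepta-2,6-dien-1-one | O=C1C=C[C@@H](OC(=O)c2ccccc2)[C@@H](O[Si](C)(C)C(C)(C)C)C=C1
F2 | step 3 | (4R,5S,6R,7S)-4-(benzoyloxy)-5-[(tert-butyldimethylsilyl)oxy]-6,7-dihydroxycyclohept-2-en-1-one | O=C1C=C[C@@H](OC(=O)c2ccccc2)[C@@H](O[Si](C)(C)C(C)(C)C)[C@H](O)[C@@H]1O
F0 | step 4 | none | none
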